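**Plan**

- Numbering (azulene): C3 carbinol carbon with isopropyl, C3a ring-fusion CH, C4 aroyloxy carbon, C5 CH2, C6(CH3)=C7, C8 isovaleryloxy carbon, C8a quaternary methyl carbon. The retrosynthesis first cuts the two ester C–O bonds, takes C4 back to a ketone and the C6 methyl back to an ester.
- Enabling feature: in the seven-membered ring the C6=C7 alkene and the C3a–C4 pair (a masked enol ether) flank the C5 methylene. The ring is therefore a latent cyclohepta-1,4-diene whose remaining single bond, C8–C8a, links the oxygenated CH to the quaternary methyl carbon. Cutting C8–C8a and then C5–C6 (retro-Cope, retro-cyclopropanation, a formal (4+3)) gives a cyclopentenyl 2-siloxydiene and a 4-siloxyvinyl rhodium carbenoid.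
- The cyclopentene C3a=C8a bond is cut by a retro-aldol condensation to a keto aldehyde, the ozonolysis product of (R)-terpinen-4-ol.
- Forward order: cyclohexene, then cyclopentene (ozonolysis, aldol), then cyclopropane expanded in the same flask to the seven-membered ring, then ester to methyl, enol ether to ketone, ketone to alcohol and two acylations.
- Stereochemistry: C3 comes from the chiral pool. C8 and C8a come from the catalyst-controlled cyclopropanation, relayed through the boat Cope transition state with an E enol ether. C3a is set by protonation anti to methyl and isopropyl, and C4 by hydride delivered from the C3 hydroxyl.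

Key step: step 9

Assumption: the prolinate catalyst is taken to transfer the vinylcarbenoid to the siloxy alkene with the same facial sense it shows with styrene-type alkenes, which makes Rh2(S-DOSP)4 the enantiomer that leads to cyclopropane 13; if the sense were opposite, Rh2(R-DOSP)4 would be used instead.

**Step 1**
Reactants: 1 (R)-terpinen-4-ol [(1R)-4-methyl-1-(propan-2-yl)cyclohex-3-en-1-ol]
Product: 2 triethyl{[(1R)-4-methyl-1-(propan-2-yl)cyclohex-3-en-1-yl]oxy}silane
Conditions: Et3SiOTf, 2,6-lutidine, CH2Cl2, −78 → 0 °C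
Reagents that add atoms: triethylsilyl trifluoromethanesulfonate, CC[Si](CC)(CC)OS(=O)(=O)C(F)(F)F
Why: Silylation with a silyl triflate and a hindered pyridine base works even on tertiary alcohols; the ether prevents hemiketal formation and retro-aldol cleavage after ozonolysis, and the stereocentre is not involved.

**Step 2**
Reactants: 2 triethyl{[(1R)-4-methyl-1-(propan-2-yl)cyclohex-3-en-1-yl]oxy}silane
Product: 4 (3R)-6-oxo-3-(propan-2-yl)-3-[(triethylsilyl)oxy]heptanal, via secondary ozonide 3 (not isolated)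
Conditions: O3, CH2Cl2, −78 °C; then PPh3, −78 °C → rt
Reagents that add atoms: ozone, [O-][O+]=O
Why: Ozonolysis (Criegee mechanism) of the only alkene, followed by phosphine reduction of the ozonide, gives the methyl ketone and the aldehyde; the tertiary silyl ether is inert and the stereocentre is untouched.

**Step 3**
Reactants: 4 (3R)-6-oxo-3-(propan-2-yl)-3-[(triethylsilyl)oxy]heptanal
Product: 5 (5S)-2-methyl-5-(propan-2-yl)-5-[(triethylsilyl)oxy]cyclopent-1-ene-1-carbaldehyde
Conditions: piperidine, AcOH (20 mol % each), toluene, 4 Å molecular sieves, 60 °C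
Reagents that add atoms: none
Why: Intramolecular aldol condensation through the piperidine enamine of the aldehyde, whose α carbon attacks the methyl ketone (5-enolexo-exo-trig) before water is lost into conjugation; the amine–acid buffer favours this mode over enolisation of the ketone and should be mild enough to leave the β-silyloxy group in place.

**Step 4**
Reactants: 5 (5S)-2-methyl-5-(propan-2-yl)-5-[(triethylsilyl)oxy]cyclopent-1-ene-1-carbaldehyde
Product: 6 1-[(5S)-2-methyl-5-(propan-2-yl)-5-(triethylsilyloxy)cyclopent-1-en-1-yl]ethan-1-ol (both carbinol epimers)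
Conditions: CH3MgBr, THF, −78 → 0 °C
Reagents that add atoms: methylmagnesium bromide, C[Mg]Br
Why: Grignard 1,2-addition to the enal, whose tetrasubstituted β carbon rules out conjugate addition; the new carbinol centre is erased in step 5.

**Step 5**
Reactants: 6 1-[(5S)-2-methyl-5-(propan-2-yl)-5-(triethylsilyloxy)cyclopent-1-en-1-yl]ethan-1-ol
Product: 7 1-[(5S)-2-methyl-5-(propan-2-yl)-5-(triethylsilyloxy)cyclopent-1-en-1-yl]ethan-1-one
Conditions: Dess–Martin periodinane, pyridine, CH2Cl2, 0 °C → rt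
Reagents that add atoms: none
Why: Dess–Martin oxidation of the hindered secondary allylic alcohol is fast and close to neutral, so the tertiary allylic silyl ether should survive.

**Step 6**
Reactants: 7 1-[(5S)-2-methyl-5-(propan-2-yl)-5-(triethylsilyloxy)cyclopent-1-en-1-yl]ethan-1-one
Product: 8 triethyl({1-[(5S)-2-methyl-5-(propan-2-yl)-5-(triethylsilyloxy)cyclopent-1-en-1-yl]ethenyl}oxy)silane
Conditions: LiN(i-Pr)2, THF, −78 °C; then Et3SiCl, Et3N, −78 → 0 °C
Reagents that add atoms: chlorotriethylsilane, CC[Si](CC)(CC)Cl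
Why: Kinetic deprotonation by the lithium amide at the α′ methyl group (cross-conjugated enolate, γ-deprotonation being slower at −78 °C) and O-silylation give the 2-siloxydiene.

**Step 7**
Reactants: 9 ethyl diazoacetate; 10 (tert-butyldimethylsilyloxy)acetaldehyde
Product: 11 ethyl 4-[(tert-butyldimethylsilyl)oxy]-2-diazo-3-hydroxybutanoate (racemic)
Conditions: DBU (20 mol %), CH3CN, rt
Reagents that add atoms: none
Why: Base-catalysed aldol-type addition of the acidic diazoacetate C–H to the aldehyde; the new carbinol centre is removed in step 8.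

**Step 8**
Reactants: 11 ethyl 4-[(tert-butyldimethylsilyl)oxy]-2-diazo-3-hydroxybutanoate
Product: 12 ethyl (3E)-4-[(tert-butyldimethylsilyl)oxy]-2-diazobut-3-enoate
Conditions: POCl3, Et3N, CH2Cl2, 0 °C → rt; used at once
Reagents that add atoms: none
Why: Activation of the hydroxyl as a dichlorophosphate and E2 elimination; the diazo carbon bears no hydrogen, so elimination can only run toward the silyloxymethylene group, and the anti-periplanar pathway with the silyloxy group remote from the ester-bearing carbon should give the E enol ether.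

**Step 9**
Reactants: 8 triethyl({1-[(5S)-2-methyl-5-(propan-2-yl)-5-(triethylsilyloxy)cyclopent-1-en-1-yl]ethenyl}oxy)silane; 12 ethyl (3E)-4-[(tert-butyldimethylsilyl)oxy]-2-diazobut-3-enoate
Product: 14 ethyl (3S,8R,8aS)-8-[(tert-butyldimethylsilyl)oxy]-8a-methyl-3-(propan-2-yl)-3,4-bis[(triethylsilyl)oxy]-1,2,3,5,8,8a-hexahydroazulene-6-carboxylate, via cis-divinylcyclopropane 13 (not isolated)
Conditions: Rh2(S-DOSP)4 (2 mol %), hexanes, −40 °C → rt, slow addition of 12 (1.5 equiv); then toluene, 100 °C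
Reagents that add atoms: none
Why: The divalent rhodium carboxylate Rh2(S-DOSP)4 (dirhodium tetrakis[(S)-N-(4-dodecylbenzenesulfonyl)prolinate]) decomposes 12 to a donor–acceptor vinylcarbenoid, which adds in a concerted, asynchronous (2+1) fashion across the CH2=C(OSiEt3) alkene of 8 and closes the three-membered ring with the vinyl group cis to the cyclopentenyl group; on heating, 13 undergoes a [3,3] sigmatropic (Cope) shift through a boat transition state that breaks the cyclopropane bond between the ester-bearing and siloxy-bearing carbons and closes the seven-membered ring by joining the CH(OSi) terminus to the methyl-bearing ring carbon. The closest known reaction type is the tandem cyclopropanation/Cope rearrangement (formal (4+3) cycloaddition) of vinyldiazoacetates with 2-siloxy-1,3-dienes. The two cyclopropane stereocentres are set by the chiral prolinate catalyst together with the inherent preference of donor–acceptor carbenoids to place the alkene substituent cis to the donor group. The boat geometry relays them to C8 and C8a: the E enol ether places the silyloxy group trans to the angular methyl, and the absolute sense of the cyclopropane makes the new bond form on the cyclopentene face that carries the tertiary silyloxy group, opposite the isopropyl group. The step needs site selectivity for the terminal alkene, cis selectivity and the right cyclopropane sense; the first is secured by the electron-rich, unhindered siloxy alkene of 8 (the tetrasubstituted ring alkene is inaccessible) and the others by the catalyst, while the weak bond between the ester and siloxy carbons should offset the penalty of the ring methyl pointing inward, so that moderate heating suffices.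

**Step 10**
Reactants: 14 ethyl (3S,8R,8aS)-8-[(tert-butyldimethylsilyl)oxy]-8a-methyl-3-(propan-2-yl)-3,4-bis[(triethylsilyl)oxy]-1,2,3,5,8,8a-hexahydroazulene-6-carboxylate
Product: 15 [(3S,8R,8aS)-8-[(tert-butyldimethylsilyl)oxy]-8a-methyl-3-(propan-2-yl)-3,4-bis[(triethylsilyl)oxy]-1,2,3,5,8,8a-hexahydroazulen-6-yl]methanol
Conditions: i-Bu2AlH, CH2Cl2, −78 °C; aqueous potassium sodium tartrate work-up
Reagents that add atoms: none
Why: 1,2-Reduction of the conjugated ester by the aluminium hydride at low temperature stops at the allylic alcohol and leaves the silyl ethers and the silyl enol ether untouched.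

**Step 11**
Reactants: 15 [(3S,8R,8aS)-8-[(tert-butyldimethylsilyl)oxy]-8a-methyl-3-(propan-2-yl)-3,4-bis[(triethylsilyl)oxy]-1,2,3,5,8,8a-hexahydroazulen-6-yl]methanol
Product: 17 tert-butyl{[(3S,8R,8aS)-6,8a-dimethyl-3-(propan-2-yl)-3,4-bis(triethylsilyloxy)-1,2,3,5,8,8a-hexahydroazulen-8-yl]oxy}dimethylsilane, via allylic mesylate 16 (not isolated)
Conditions: MsCl, Et3N, THF, −20 °C; then LiEt3BH, −20 → 0 °C
Reagents that add atoms: none
Why: Sulfonylation followed by SN2 hydride displacement with the trialkylborohydride (deoxygenation of a primary allylic alcohol) should give the vinylic methyl group without allylic transposition, because the SN2′ site C7 is shielded by the silyloxy-bearing C8 and the quaternary C8a.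

**Step 12**
Reactants: 17 tert-butyl{[(3S,8R,8aS)-6,8a-dimethyl-3-(propan-2-yl)-3,4-bis(triethylsilyloxy)-1,2,3,5,8,8a-hexahydroazulen-8-yl]oxy}dimethylsilane
Product: 18 (3S,3aR,8R,8aS)-3,8-dihydroxy-6,8a-dimethyl-3-(propan-2-yl)-2,3,3a,5,8,8a-hexahydroazulen-4(1H)-one
Conditions: HF·pyridine, pyridine, THF, 0 °C → rt
Reagents that add atoms: none
Why: Fluoride-driven desilylation frees both alcohols and the enol, which is protonated kinetically at C3a on the face opposite the angular methyl and the isopropyl group (both flank that carbon on the other face), giving the trans ring fusion; the buffered medium should limit migration of the C6=C7 alkene.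

**Step 13**
Reactants: 18 (3S,3aR,8R,8aS)-3,8-dihydroxy-6,8a-dimethyl-3-(propan-2-yl)-2,3,3a,5,8,8a-hexahydroazulen-4(1H)-one; 19 isovaleryl chloride (3-methylbutanoyl chloride)
Product: 20 (3S,3aR,8R,8aS)-3-hydroxy-6,8a-dimethyl-4-oxo-3-(propan-2-yl)-1,2,3,3a,4,5,8,8a-octahydroazulen-8-yl 3-methylbutanoate
Conditions: pyridine, DMAP (cat.), CH2Cl2, 0 °C
Reagents that add atoms: none
Why: DMAP-catalysed acyl transfer acylates the secondary allylic hydroxyl, while the tertiary hydroxyl is too hindered to react and the mild base should not enolise the ketone appreciably.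

**Step 14**
Reactants: 20 (3S,3aR,8R,8aS)-3-hydroxy-6,8a-dimethyl-4-oxo-3-(propan-2-yl)-1,2,3,3a,4,5,8,8a-octahydroazulen-8-yl 3-methylbutanoate
Product: 21 (3S,3aS,4R,8R,8aS)-3,4-dihydroxy-6,8a-dimethyl-3-(propan-2-yl)-1,2,3,3a,4,5,8,8a-octahydroazulen-8-yl 3-methylbutanoate
Conditions: Me4NBH(OAc)3, CH3CN/AcOH, −20 °C
Reagents that add atoms: none
Why: Hydroxyl-directed (Evans–Saksena) reduction, in which the C3 hydroxyl exchanges onto boron and delivers hydride intramolecularly to the face of the C4 ketone that it occupies, so that the new C4 hydroxyl ends anti to the C3 hydroxyl.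

**Step 15**
Reactants: 21 (3S,3aS,4R,8R,8aS)-3,4-dihydroxy-6,8a-dimethyl-3-(propan-2-yl)-1,2,3,3a,4,5,8,8a-octahydroazulen-8-yl 3-methylbutanoate; 22 4-[(tert-butyldimethylsilyl)oxy]benzoic acid
Product: 24 (3S,3aS,4R,8R,8aS)-3-hydroxy-6,8a-dimethyl-8-[(3-methylbutanoyl)oxy]-3-(propan-2-yl)-1,2,3,3a,4,5,8,8a-octahydroazulen-4-yl 4-[(tert-butyldimethylsilyl)oxy]benzoate, via acid chloride 23 (not isolated)
Conditions: 22, (COCl)2, DMF (cat.), CH2Cl2, 0 °C → rt, evaporate; then 21, Et3N, DMAP, CH2Cl2, rt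
Reagents that add atoms: none
Why: Acylation of the hindered secondary alcohol by the acid chloride under nucleophilic (DMAP) catalysis; the tertiary hydroxyl does not compete and the aryl silyl ether keeps the phenol from acylating itself.

**Step 16**
Reactants: 24 (3S,3aS,4R,8R,8aS)-3-hydroxy-6,8a-dimethyl-8-[(3-methylbutanoyl)oxy]-3-(propan-2-yl)-1,2,3,3a,4,5,8,8a-octahydroazulen-4-yl 4-[(tert-butyldimethylsilyl)oxy]benzoate
Product: 25 (3S,3aS,4R,8R,8aS)-3-hydroxy-6,8a-dimethyl-8-[(3-methylbutanoyl)oxy]-3-(propan-2-yl)-1,2,3,3a,4,5,8,8a-octahydroazulen-4-yl 4-hydroxybenzoate (CNP0086724.4)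
Conditions: Bu4NF, AcOH, THF, 0 °C
Reagents that add atoms: none
Why: Fluoride cleaves the aryl silyl ether far faster than it could attack the two alkyl esters, and the acetic acid buffer should prevent acyl migration or ester cleavage by the phenoxide.

**Compound list**

1 | (R)-terpinen-4-ol, (1R)-4-methyl-1-(propan-2-yl)cyclohex-3-en-1-ol | CC1=CC[C@@](O)(C(C)C)CC1 | starting material
2 | triethyl{[(1R)-4-methyl-1-(propan-2-yl)cyclohex-3-en-1-yl]oxy}silane | CC1=CC[C@@](O[Si](CC)(CC)CC)(C(C)C)CC1 | intermediate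
3 | secondary ozonide of 2, 1-methyl-4-(propan-2-yl)-4-(triethylsilyloxy)-7,8,9-trioxabicyclo[4.2.1]nonane (carbinol centre as in 2, bridgehead diastereomers) | CC12CC[C@](O[Si](CC)(CC)CC)(C(C)C)CC(OO1)O2 | intermediate
4 | (3R)-6-oxo-3-(propan-2-yl)-3-[(triethylsilyl)oxy]heptanal | CC(=O)CC[C@](O[Si](CC)(CC)CC)(C(C)C)CC=O | intermediate
5 | (5S)-2-methyl-5-(propan-2-yl)-5-[(triethylsilyl)oxy]cyclopent-1-ene-1-carbaldehyde | O=CC1=C(C)CC[C@]1(O[Si](CC)(CC)CC)C(C)C | intermediate
6 | 1-[(5S)-2-methyl-5-(propan-2-yl)-5-(triethylsilyloxy)cyclopent-1-en-1-yl]ethan-1-ol (both carbinol epimers) | CC(O)C1=C(C)CC[C@]1(O[Si](CC)(CC)CC)C(C)C | intermediate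
7 | 1-[(5S)-2-methyl-5-(propan-2-yl)-5-(triethylsilyloxy)cyclopent-1-en-1-yl]ethan-1-one | CC(=O)C1=C(C)CC[C@]1(O[Si](CC)(CC)CC)C(C)C | intermediate
8 | triethyl({1-[(5S)-2-methyl-5-(propan-2-yl)-5-(triethylsilyloxy)cyclopent-1-en-1-yl]ethenyl}oxy)silane | C=C(O[Si](CC)(CC)CC)C1=C(C)CC[C@]1(O[Si](CC)(CC)CC)C(C)C | intermediate
9 | ethyl diazoacetate | CCOC(=O)C=[N+]=[N-] | starting material
10 | (tert-butyldimethylsilyloxy)acetaldehyde | O=CCO[Si](C)(C)C(C)(C)C | starting material
11 | ethyl 4-[(tert-butyldimethylsilyl)oxy]-2-diazo-3-hydroxybutanoate (racemic) | CCOC(=O)C(=[N+]=[N-])C(O)CO[Si](C)(C)C(C)(C)C | intermediate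
12 | ethyl (3E)-4-[(tert-butyldimethylsilyl)oxy]-2-diazobut-3-enoate | CCOC(=O)C(=[N+]=[N-])/C=C/O[Si](C)(C)C(C)(C)C | intermediate
13 | ethyl (1S,2R)-1-{(E)-2-[(tert-butyldimethylsilyl)oxy]ethenyl}-2-[(5S)-2-methyl-5-(propan-2-yl)-5-(triethylsilyloxy)cyclopent-1-en-1-yl]-2-(triethylsilyloxy)cyclopropane-1-carboxylate | CCOC(=O)[C@]1(/C=C/O[Si](C)(C)C(C)(C)C)C[C@@]1(O[Si](CC)(CC)CC)C2=C(C)CC[C@]2(O[Si](CC)(CC)CC)C(C)C | intermediate
14 | ethyl (3S,8R,8aS)-8-[(tert-butyldimethylsilyl)oxy]-8a-methyl-3-(propan-2-yl)-3,4-bis[(triethylsilyl)oxy]-1,2,3,5,8,8a-hexahydroazulene-6-carboxylate | CCOC(=O)C1=C[C@@H](O[Si](C)(C)C(C)(C)C)[C@@]2(C)CC[C@](O[Si](CC)(CC)CC)(C(C)C)C2=C(O[Si](CC)(CC)CC)C1 | intermediate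
15 | [(3S,8R,8aS)-8-[(tert-butyldimethylsilyl)oxy]-8a-methyl-3-(propan-2-yl)-3,4-bis[(triethylsilyl)oxy]-1,2,3,5,8,8a-hexahydroazulen-6-yl]methanol | OCC1=C[C@@H](O[Si](C)(C)C(C)(C)C)[C@@]2(C)CC[C@](O[Si](CC)(CC)CC)(C(C)C)C2=C(O[Si](CC)(CC)CC)C1 | intermediate
16 | methanesulfonate of 15 | CS(=O)(=O)OCC1=C[C@@H](O[Si](C)(C)C(C)(C)C)[C@@]2(C)CC[C@](O[Si](CC)(CC)CC)(C(C)C)C2=C(O[Si](CC)(CC)CC)C1 | intermediate
17 | tert-butyl{[(3S,8R,8aS)-6,8a-dimethyl-3-(propan-2-yl)-3,4-bis(triethylsilyloxy)-1,2,3,5,8,8a-hexahydroazulen-8-yl]oxy}dimethylsilane | CC1=C[C@@H](O[Si](C)(C)C(C)(C)C)[C@@]2(C)CC[C@](O[Si](CC)(CC)CC)(C(C)C)C2=C(O[Si](CC)(CC)CC)C1 | intermediate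
18 | (3S,3aR,8R,8aS)-3,8-dihydroxy-6,8a-dimethyl-3-(propan-2-yl)-2,3,3a,5,8,8a-hexahydroazulen-4(1H)-one | CC1=C[C@@H](O)[C@@]2(C)CC[C@](O)(C(C)C)[C@@H]2C(=O)C1 | intermediate
19 | isovaleryl chloride (3-methylbutanoyl chloride) | CC(C)CC(=O)Cl | starting material
20 | (3S,3aR,8R,8aS)-3-hydroxy-6,8a-dimethyl-4-oxo-3-(propan-2-yl)-1,2,3,3a,4,5,8,8a-octahydroazulen-8-yl 3-methylbutanoate | CC1=C[C@@H](OC(=O)CC(C)C)[C@@]2(C)CC[C@](O)(C(C)C)[C@@H]2C(=O)C1 | intermediate
21 | (3S,3aS,4R,8R,8aS)-3,4-dihydroxy-6,8a-dimethyl-3-(propan-2-yl)-1,2,3,3a,4,5,8,8a-octahydroazulen-8-yl 3-methylbutanoate | CC1=C[C@@H](OC(=O)CC(C)C)[C@@]2(C)CC[C@](O)(C(C)C)[C@@H]2[C@H](O)C1 | intermediate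
22 | 4-[(tert-butyldimethylsilyl)oxy]benzoic acid | CC(C)(C)[Si](C)(C)Oc1ccc(cc1)C(=O)O | starting material
23 | 4-[(tert-butyldimethylsilyl)oxy]benzoyl chloride | CC(C)(C)[Si](C)(C)Oc1ccc(cc1)C(=O)Cl | intermediate
24 | (3S,3aS,4R,8R,8aS)-3-hydroxy-6,8a-dimethyl-8-[(3-methylbutanoyl)oxy]-3-(propan-2-yl)-1,2,3,3a,4,5,8,8a-octahydroazulen-4-yl 4-[(tert-butyldimethylsilyl)oxy]benzoate | CC1=C[C@@H](OC(=O)CC(C)C)[C@@]2(C)CC[C@](O)(C(C)C)[C@@H]2[C@H](OC(=O)c2ccc(O[Si](C)(C)C(C)(C)C)cc2)C1 | intermediate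
25 | (3S,3aS,4R,8R,8aS)-3-hydroxy-6,8a-dimethyl-8-[(3-methylbutanoyl)oxy]-3-(propan-2-yl)-1,2,3,3a,4,5,8,8a-octahydroazulen-4-yl 4-hydroxybenzoate | CC1=C[C@@H](OC(=O)CC(C)C)[C@@]2(C)CC[C@](O)(C(C)C)[C@@H]2[C@H](OC(=O)c2ccc(O)cc2)C1 | target

**Step count and risks**

Total step count: 16. Longest linear sequence: 14 steps (steps 1–6 and 9–16, from (R)-terpinen-4-ol).

Steps most likely to fail:

1. Step 9. The bond of cyclopropane 13 that carries the siloxy and ester groups may break heterolytically, and the resulting zwitterion may close to a five-membered ring. The cyclopropanation of the 1,1-disubstituted siloxy alkene may also show poor cis selectivity. Both would compete with a sigmatropic shift that is slowed by the inward ring methyl. The fallback removes the donor group from the cyclopropane and brings in the C4 oxygen afterwards. It sets out from 5 and 12. Wittig methylenation of 5 (Ph3P=CH2 from Ph3PCH3Br and KOt-Bu, THF) would give triethyl{[(1S)-2-ethenyl-3-methyl-1-(propan-2-yl)cyclopent-2-en-1-yl]oxy}silane F1, a 1-vinylcycloalkene of the kind that is a standard partner in this annulation. Reaction with 12 under Rh2(S-DOSP)4 would give the all-carbon cis-divinylcyclopropane F2, which cannot ionise and so tolerates stronger heating (xylene, 140 °C) to the cycloheptadiene ester F3. Hydroboration–oxidation (BH3·SMe2, THF, 0 °C; NaBO3·4H2O) of the electron-rich C3a=C4 alkene, in the presence of the unreactive enoate, should add H to C3a and OH to C4 syn on the face opposite methyl and isopropyl, giving hydroxy ester F4 with the ring-fusion hydrogen set stereospecifically. Reduction with i-Bu2AlH would give diol F5; selective mesylation of the primary allylic hydroxyl (primary mesylate F6) and LiEt3BH would give the methyl compound F7. Dess–Martin oxidation would give ketone F8, and HF·pyridine would return the route to 18 before step 13.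

2. Step 12. During the long exposure needed to cleave the hindered secondary silyl ether, the C6=C7 alkene may migrate into conjugation with the ketone, the tertiary β-hydroxyl may be lost by elimination, and the ring-fusion carbon may equilibrate. The fallback stages the desilylation and reverses the order of the two acylations, so that the ketone exists only briefly. It sets out from 17. Short treatment with HF·pyridine/pyridine (THF, −20 → 0 °C) should remove only the two triethylsilyl groups and give the hydroxy ketone 8-silyl ether F9. This would be reduced at once with Me4NBH(OAc)3 to the diol F10 and acylated at the C4 hydroxyl with 23 (made from 22 as in step 15; Et3N, DMAP) to the aroate F11. With no ketone left, HF·pyridine at rt should cleave the alkyl silyl ether while the aryl silyl ether, which is slower under acidic fluoride, stays, giving the diol aroate F12. Acylation with 19 (pyridine, DMAP) would then rejoin the route at 24 before step 16.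

3. Step 8. The elimination may give E/Z mixtures, and the electron-rich vinyldiazo ester may cyclise to a pyrazole on handling. The fallback makes the diazo group last, by diazo transfer, instead of carrying it through a dehydration. It sets out from 10. A Z-selective Horner–Wadsworth–Emmons reaction with ethyl (diphenoxyphosphoryl)acetate (NaH, THF, −78 °C) would give ethyl (2Z)-4-[(tert-butyldimethylsilyl)oxy]but-2-enoate F13. γ-Deprotonation with LiN(SiMe3)2 (THF, −78 °C) and diazo transfer from 4-acetamidobenzenesulfonyl azide at the α carbon would give 12 directly. The (Z)-enoate is expected to be deprotonated through the conformer that leads to the E geometry of the new C3=C4 bond, and 12 would be taken straight into step 9.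

**Further compounds**

F1 | step 9 | triethyl{[(1S)-2-ethenyl-3-methyl-1-(propan-2-yl)cyclopent-2-en-1-yl]oxy}silane | C=CC1=C(C)CC[C@]1(O[Si](CC)(CC)CC)C(C)C
F2 | step 9 | ethyl (1R,2S)-1-{(E)-2-[(tert-butyldimethylsilyl)oxy]ethenyl}-2-[(5S)-2-methyl-5-(propan-2-yl)-5-(triethylsilyloxy)cyclopent-1-en-1-yl]cyclopropane-1-carboxylate | CCOC(=O)[C@]1(/C=C/O[Si](C)(C)C(C)(C)C)C[C@H]1C2=C(C)CC[C@]2(O[Si](CC)(CC)CC)C(C)C
F3 | step 9 | ethyl (3S,8R,8aS)-8-[(tert-butyldimethylsilyl)oxy]-8a-methyl-3-(propan-2-yl)-3-[(triethylsilyl)oxy]-1,2,3,5,8,8a-hexahydroazulene-6-carboxylate | CCOC(=O)C1=C[C@@H](O[Si](C)(C)C(C)(C)C)[C@@]2(C)CC[C@](O[Si](CC)(CC)CC)(C(C)C)C2=CC1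
F4 | step 9 | ethyl (3S,3aS,4S,8R,8aS)-8-[(tert-butyldimethylsilyl)oxy]-4-hydroxy-8a-methyl-3-(propan-2-yl)-3-[(triethylsilyl)oxy]-1,2,3,3a,4,5,8,8a-octahydroazulene-6-carboxylate | CCOC(=O)C1=C[C@@H](O[Si](C)(C)C(C)(C)C)[C@@]2(C)CC[C@](O[Si](CC)(CC)CC)(C(C)C)[C@@H]2[C@@H](O)C1
F5 | step 9 | (3S,3aS,4S,8R,8aS)-8-[(tert-butyldimethylsilyl)oxy]-6-(hydroxymethyl)-8a-methyl-3-(propan-2-yl)-3-[(triethylsilyl)oxy]-1,2,3,3a,4,5,8,8a-octahydroazulen-4-ol | OCC1=C[C@@H](O[Si](C)(C)C(C)(C)C)[C@@]2(C)CC[C@](O[Si](CC)(CC)CC)(C(C)C)[C@@H]2[C@@H](O)C1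
F6 | step 9 | primary methanesulfonate of F5 | CS(=O)(=O)OCC1=C[C@@H](O[Si](C)(C)C(C)(C)C)[C@@]2(C)CC[C@](O[Si](CC)(CC)CC)(C(C)C)[C@@H]2[C@@H](O)C1
F7 | step 9 | (3S,3aS,4S,8R,8aS)-8-[(tert-butyldimethylsilyl)oxy]-6,8a-dimethyl-3-(propan-2-yl)-3-[(triethylsilyl)oxy]-1,2,3,3a,4,5,8,8a-octahydroazulen-4-ol | CC1=C[C@@H](O[Si](C)(C)C(C)(C)C)[C@@]2(C)CC[C@](O[Si](CC)(CC)CC)(C(C)C)[C@@H]2[C@@H](O)C1
F8 | step 9 | (3S,3aR,8R,8aS)-8-[(tert-butyldimethylsilyl)oxy]-6,8a-dimethyl-3-(propan-2-yl)-3-[(triethylsilyl)oxy]-2,3,3a,5,8,8a-hexahydroazulen-4(1H)-one | CC1=C[C@@H](O[Si](C)(C)C(C)(C)C)[C@@]2(C)CC[C@](O[Si](CC)(CC)CC)(C(C)C)[C@@H]2C(=O)C1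
F9 | step 12 | (3S,3aR,8R,8aS)-8-[(tert-butyldimethylsilyl)oxy]-3-hydroxy-6,8a-dimethyl-3-(propan-2-yl)-2,3,3a,5,8,8a-hexahydroazulen-4(1H)-one | CC1=C[C@@H](O[Si](C)(C)C(C)(C)C)[C@@]2(C)CC[C@](O)(C(C)C)[C@@H]2C(=O)C1
F10 | step 12 | (3S,3aS,4R,8R,8aS)-8-[(tert-butyldimethylsilyl)oxy]-6,8a-dimethyl-3-(propan-2-yl)-1,2,3,3a,4,5,8,8a-octahydroazulene-3,4-diol | CC1=C[C@@H](O[Si](C)(C)C(C)(C)C)[C@@]2(C)CC[C@](O)(C(C)C)[C@@H]2[C@H](O)C1
F11 | step 12 | (3S,3aS,4R,8R,8aS)-8-[(tert-butyldimethylsilyl)oxy]-3-hydroxy-6,8a-dimethyl-3-(propan-2-yl)-1,2,3,3a,4,5,8,8a-octahydroazulen-4-yl 4-[(tert-butyldimethylsilyl)oxy]benzoate | CC1=C[C@@H](O[Si](C)(C)C(C)(C)C)[C@@]2(C)CC[C@](O)(C(C)C)[C@@H]2[C@H](OC(=O)c2ccc(O[Si](C)(C)C(C)(C)C)cc2)C1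
F12 | step 12 | (3S,3aS,4R,8R,8aS)-3,8-dihydroxy-6,8a-dimethyl-3-(propan-2-yl)-1,2,3,3a,4,5,8,8a-octahydroazulen-4-yl 4-[(tert-butyldimethylsilyl)oxy]benzoate | CC1=C[C@@H](O)[C@@]2(C)CC[C@](O)(C(C)C)[C@@H]2[C@H](OC(=O)c2ccc(O[Si](C)(C)C(C)(C)C)cc2)C1
F13 | step 8 | ethyl (2Z)-4-[(tert-butyldimethylsilyl)oxy]but-2-enoate | CCOC(=O)/C=C\CO[Si](C)(C)C(C)(C)C
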